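**Plan**
- Retrosynthesis: cut the two gallate esters and the two interflavan C4–C8 bonds, then open ring C of each flavan unit across C2–C3 and C4–C4a (shown for the terminal unit).
- Enabling feature: O1 lies between C8a of the phloroglucinol ring A and C2, which carries the catechol ring B. The ion O1=C2(+) conjugated with C8a=C4a is therefore a cationic 2-oxadiene, and ring C is its [4+2] adduct with the C3=C4 unit of an enediol acetonide.
- Forward: mixed aryl methyl acetal, then the cycloadduct (ring C with a 3,4-acetonide as temporary ring). Its C4–O bond is removed by hydride for the terminal unit and used as leaving group for two C4-to-C8 couplings built from the terminal unit upward. Double galloylation comes between the couplings, the last electrophile carries a temporary bromine cap at C8, and global hydrogenolysis ends the route.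
- Stereochemistry: C2 and C3 of every unit come from the catalyst-controlled endo cycloaddition (2R, 2,3-cis). C4 of the two extender units comes from attack anti to the 3-oxygen and the 2-aryl group (4β, 3,4-trans).

Key step: step 3

Assumption: 2,2-dimethyl-1,3-dioxole is taken as a catalogue compound; the acid of step 3 is used as whichever enantiomer delivers the 2R series.

Step 1
Reactants: 1 3,4-bis(benzyloxy)benzaldehyde
Product: 2 3,4-bis(benzyloxy)benzaldehyde dimethyl acetal
Conditions: HC(OMe)3 (3 equiv), MeOH, p-TsOH·H2O (1 mol %), 50 °C; Et3N, concentrate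
Reagents that add atoms: trimethyl orthoformate, COC(OC)OC; methanol (solvent), CO
Why: Acid-catalysed acetalisation with an orthoester as water scavenger is routine and gives the carrier of C2 with ring B at the acetal oxidation level.

Step 2
Reactants: 2 3,4-bis(benzyloxy)benzaldehyde dimethyl acetal; 3 3,5-bis(benzyloxy)phenol
Product: 5 racemic 3,4-bis(benzyloxy)benzaldehyde methyl 3,5-bis(benzyloxy)phenyl acetal, via α-chloro ether 4 (not isolated)
Conditions: AcCl (1.1 equiv), SOCl2 (2 mol %), CH2Cl2, 0 °C to rt, evaporate; then 3, iPr2NEt, CH2Cl2, −40 to 0 °C; chromatography on Et3N-treated silica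
Reagents that add atoms: none
Why: Acetal–acyl chloride exchange gives the α-chloro ether, which should alkylate the phenol on oxygen as in a methoxymethyl ether formation; the acetal carbon is racemic but becomes planar in step 3.

Step 3
Reactants: 5 racemic mixed acetal; 6 2,2-dimethyl-1,3-dioxole
Product: 9 all-cis (2R,3S,4R)-5,7,3',4'-tetra-O-benzylflavan-3,4-diol 3,4-acetonide, via aryl oxocarbenium ion 7 (not isolated), via dioxolenium ion 8 (not isolated)
Conditions: 3,3'-bis(2,4,6-triisopropylphenyl)-1,1'-binaphthyl-2,2'-diyl N-triflylphosphoramide (5 mol %, one antipode, chosen to give 2R), 6 (3 equiv), 5 Å molecular sieves, toluene/CH2Cl2, −60 °C; Et3N quench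
Reagents that add atoms: none
Why: Proposed new method: the chiral acid should protonate the methoxy oxygen of 5 and expel methanol to give the E-configured aryl oxocarbenium ion 7 (O1=C2 conjugated with C8a=C4a of ring A) as a contact ion pair with the phosphoramide anion; one of the equivalent alkene carbons of 6 then adds to C2 and becomes C3, and the dioxolenium ion 8 is captured by C4a with return of the ring proton to the catalyst, so that C2–C3 and C4–C4a form in one operation. The closest known reaction type is the oxa-Povarov reaction of phenol-derived mixed acetals with alkenes under achiral Lewis acids such as SnCl4, together with the enantioselective aza-Povarov reaction of enol ethers under chiral phosphoric acids; the new element is counter-anion control in the oxygen series. Ring C closes as a formal polar [4+2] cycloaddition, the second bond by 6-exo-trig Friedel–Crafts attack of C4a on the dioxolenium carbon, and the five-membered acetonide ring enforces the 3,4-cis fusion. C2 (R) should be set by the anion shielding one face of 7, C3 by the endo approach of 6 with its oxygens under the cationic heterodiene, which places the 3-oxygen cis to the 2-aryl group, and C4 follows from the ring fusion. The step needs enantioface control, endo selectivity and ionisation by loss of methanol and not of the phenol; the first two rest on the tight ion pair at low temperature, the third on the higher basicity of the alkyl oxygen and on the sieves binding methanol. No regiochemical question arises, because the two ortho positions of the 3,5-dibenzyloxyphenyl ring and the two alkene carbons of 6 are each equivalent by symmetry.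

Step 4
Reactants: 9 all-cis flavan-3,4-diol acetonide
Product: 11 5,7,3',4'-tetra-O-benzyl-(−)-epicatechin, via hemiketal-armed C4 cation 10 (not isolated)
Conditions: Et3SiH (10 equiv), CF3CO2H (3 equiv), CH2Cl2, −40 °C, slow addition of 9; aq. NaHCO3
Reagents that add atoms: none
Why: Ionic hydrogenation: the protic acid should open the benzylic C4–O bond because the cation 10 is stabilised by the 5,7-dioxygenated ring A and O1, the silane delivers hydride to C4, and the 2-hydroxyprop-2-yl arm left on O3 falls away as acetone, so C2 and C3 are untouched.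

Step 5
Reactants: 9 all-cis flavan-3,4-diol acetonide; 11 5,7,3',4'-tetra-O-benzyl-(−)-epicatechin
Product: 13 5,7,3',4'-tetra-O-benzylepicatechin-(4β→8)-5,7,3',4'-tetra-O-benzylepicatechin (both 3-OH free), via silyl-ketal-armed C4 cation 12 (not isolated)
Conditions: 11 (3 equiv, excess recovered), Me3SiOSO2CF3 (0.2 equiv), CH2Cl2, −78 °C, slow addition of 9; aq. NaHCO3
Reagents that add atoms: none
Why: Silyl triflate ionisation of a 4-alkoxyflavan and Friedel–Crafts capture by C8 of a benzylated flavan is the standard interflavan coupling: silylation of O4 opens the C4–O bond to the cation 12, attack anti to the 3-oxygen and the 2-aryl group should set the 4β (3,4-trans) configuration, C8 is preferred over C6, the proton released cleaves the silyl ketal arm on O3 to acetone with return of the silyl triflate, and the excess of 11 suppresses self-condensation.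

Step 6
Reactants: 13 octa-O-benzyl dimer diol; 14 3,4,5-tris(benzyloxy)benzoic acid
Product: 15 3-O-(tri-O-benzylgalloyl)-tetra-O-benzylepicatechin-(4β→8)-3-O-(tri-O-benzylgalloyl)-tetra-O-benzylepicatechin
Conditions: 14 (4 equiv), DCC (4 equiv), DMAP (1 equiv), CH2Cl2, rt
Reagents that add atoms: none
Why: Steglich esterification should acylate both axial 3-hydroxy groups in one operation without touching any stereocentre.

Step 7
Reactants: 9 all-cis flavan-3,4-diol acetonide
Product: 16 8-bromo derivative of acetonide 9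
Conditions: N-bromosuccinimide (1.05 equiv), CH2Cl2, −78 to −20 °C; aq. Na2S2O3/NaHCO3
Reagents that add atoms: N-bromosuccinimide, O=C1CCC(=O)N1Br
Why: Electrophilic aromatic bromination should take place on the phloroglucinol-type ring A, at C8 in preference to C6 as in benzylated flavan-3-ols, and installs a temporary cap that leaves the acetonide and all stereocentres untouched and is removed in step 9.

Step 8
Reactants: 15 dimer digallate; 16 8-bromo acetonide
Product: 18 8-bromo-octadeca-O-benzyl ether of the target (top 3-OH free), via 8-bromo silyl-ketal-armed C4 cation 17 (not isolated)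
Conditions: 16 (1.5 equiv), Me3SiOSO2CF3 (0.3 equiv), CH2Cl2, −78 to −40 °C, slow addition of 16; aq. NaHCO3
Reagents that add atoms: none
Why: Same cationic Friedel–Crafts interflavan coupling as step 5: the only free C8 of 15 is in its upper unit and should attack the cation 17 anti to the 3-oxygen and the 2-aryl group to give the 4β bond, the bromine at C8 of the electrophile blocks its self-condensation and any further chain growth so that 16 can be used in excess, and the 3-hydroxy group released on the new top unit stays free because galloylation is already complete.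

Step 9
Reactants: 18 8-bromo-octadeca-O-benzyl trimer
Product: 19 epicatechin-(4β→8)-epicatechin 3-O-gallate-(4β→8)-epicatechin 3-O-gallate (CNP0279403.1)
Conditions: H2 (1 atm), Pd(OH)2/C, NaOAc (1.5 equiv), THF/MeOH/H2O, rt; filtration under N2, Sephadex LH-20, lyophilisation
Reagents that add atoms: none
Why: Hydrogenolysis over Pd(OH)2 should cleave all eighteen benzyl ethers and the aryl C–Br bond in one operation, the acetate buffering the HBr so that the gallate esters, the acid-labile interflavan bonds and all stereocentres stay intact.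

**Compound list**
1 | 3,4-bis(benzyloxy)benzaldehyde | O=Cc1ccc(OCc2ccccc2)c(OCc2ccccc2)c1 | starting material
2 | 3,4-bis(benzyloxy)benzaldehyde dimethyl acetal | COC(OC)c1ccc(OCc2ccccc2)c(OCc2ccccc2)c1 | intermediate
3 | 3,5-bis(benzyloxy)phenol | Oc1cc(OCc2ccccc2)cc(OCc2ccccc2)c1 | starting material
4 | racemic 1,2-bis(benzyloxy)-4-[chloro(methoxy)methyl]benzene (α-chloro ether) | COC(Cl)c1ccc(OCc2ccccc2)c(OCc2ccccc2)c1 | intermediate
5 | racemic 3,4-bis(benzyloxy)benzaldehyde methyl 3,5-bis(benzyloxy)phenyl acetal | COC(Oc1cc(OCc2ccccc2)cc(OCc2ccccc2)c1)c1ccc(OCc2ccccc2)c(OCc2ccccc2)c1 | intermediate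
6 | 2,2-dimethyl-1,3-dioxole | CC1(C)OC=CO1 | starting material
7 | (E)-[3,4-bis(benzyloxy)benzylidene][3,5-bis(benzyloxy)phenyl]oxonium ion (cation of the ion pair with the chiral anion) | c1ccccc1COc1cc(OCc2ccccc2)cc(c1)/[O+]=C/c1ccc(OCc2ccccc2)c(OCc2ccccc2)c1 | intermediate
8 | dioxolenium ion after the first bond: C2 (R) carries H, ring B and the aryloxy group, C3 (S) is in the 2,2-dimethyl-1,3-dioxolane ring, C4 is its oxocarbenium carbon | CC1(C)O[C@H](C=[O+]1)[C@H](Oc1cc(OCc2ccccc2)cc(OCc2ccccc2)c1)c1ccc(OCc2ccccc2)c(OCc2ccccc2)c1 | intermediate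
9 | all-cis (2R,3S,4R)-5,7,3',4'-tetra-O-benzylflavan-3,4-diol 3,4-O-isopropylidene acetal (H2, H3 and H4 on one face) | CC1(C)O[C@@H]2[C@H](O1)c1c(OCc3ccccc3)cc(OCc3ccccc3)cc1O[C@@H]2c1ccc(OCc2ccccc2)c(OCc2ccccc2)c1 | intermediate
10 | C4 benzylic cation of (2R,3R)-5,7,3',4'-tetra-O-benzylflavan-3-ol carrying the 2-hydroxyprop-2-yl (hemiketal) arm on O3, drawn before loss of acetone | CC(C)(O)O[C@@H]1[CH+]c2c(OCc3ccccc3)cc(OCc3ccccc3)cc2O[C@@H]1c1ccc(OCc2ccccc2)c(OCc2ccccc2)c1 | intermediate
11 | (2R,3R)-5,7,3',4'-tetra-O-benzylepicatechin | O[C@@H]1Cc2c(OCc3ccccc3)cc(OCc3ccccc3)cc2O[C@@H]1c1ccc(OCc2ccccc2)c(OCc2ccccc2)c1 | intermediate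
12 | C4 benzylic cation of (2R,3R)-5,7,3',4'-tetra-O-benzylflavan-3-ol carrying the 2-(trimethylsilyloxy)prop-2-yl (silyl ketal) arm on O3 | C[Si](C)(C)OC(C)(C)O[C@@H]1[CH+]c2c(OCc3ccccc3)cc(OCc3ccccc3)cc2O[C@@H]1c1ccc(OCc2ccccc2)c(OCc2ccccc2)c1 | intermediate
13 | tetra-O-benzylepicatechin-(4β→8)-tetra-O-benzylepicatechin, both 3-OH free | O[C@@H]1[C@@H](c2c(OCc5ccccc5)cc(OCc5ccccc5)c3c2O[C@H](c2ccc(OCc5ccccc5)c(OCc5ccccc5)c2)[C@H](O)C3)c2c(OCc5ccccc5)cc(OCc5ccccc5)cc2O[C@@H]1c1ccc(OCc5ccccc5)c(OCc5ccccc5)c1 | intermediate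
14 | 3,4,5-tris(benzyloxy)benzoic acid | O=C(O)c1cc(OCc2ccccc2)c(OCc2ccccc2)c(OCc2ccccc2)c1 | starting material
15 | dimer 13 with both 3-OH groups esterified by 3,4,5-tris(benzyloxy)benzoic acid | O=C(O[C@@H]1[C@@H](c2c(OCc5ccccc5)cc(OCc5ccccc5)c3c2O[C@H](c2ccc(OCc5ccccc5)c(OCc5ccccc5)c2)[C@H](OC(=O)c2cc(OCc5ccccc5)c(OCc5ccccc5)c(OCc5ccccc5)c2)C3)c2c(OCc5ccccc5)cc(OCc5ccccc5)cc2O[C@@H]1c1ccc(OCc5ccccc5)c(OCc5ccccc5)c1)c1cc(OCc5ccccc5)c(OCc5ccccc5)c(OCc5ccccc5)c1 | intermediate
16 | all-cis (2R,3S,4R)-8-bromo-5,7,3',4'-tetra-O-benzylflavan-3,4-diol 3,4-O-isopropylidene acetal | CC1(C)O[C@@H]2[C@H](O1)c1c(OCc3ccccc3)cc(OCc3ccccc3)c(Br)c1O[C@@H]2c1ccc(OCc2ccccc2)c(OCc2ccccc2)c1 | intermediate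
17 | C4 benzylic cation of (2R,3R)-8-bromo-5,7,3',4'-tetra-O-benzylflavan-3-ol carrying the 2-(trimethylsilyloxy)prop-2-yl arm on O3 | C[Si](C)(C)OC(C)(C)O[C@@H]1[CH+]c2c(OCc3ccccc3)cc(OCc3ccccc3)c(Br)c2O[C@@H]1c1ccc(OCc2ccccc2)c(OCc2ccccc2)c1 | intermediate
18 | target with all eighteen phenolic OH groups as benzyl ethers and bromine at C8 of the top unit, top 3-OH free; all units 2,3-cis, both interflavan bonds 4β→8 | O=C(O[C@@H]1[C@@H](c2c(OCc5ccccc5)cc(OCc5ccccc5)c3c2O[C@H](c2ccc(OCc5ccccc5)c(OCc5ccccc5)c2)[C@H](OC(=O)c2cc(OCc5ccccc5)c(OCc5ccccc5)c(OCc5ccccc5)c2)C3)c2c(OCc5ccccc5)cc(OCc5ccccc5)c([C@H]3c4c(OCc5ccccc5)cc(OCc5ccccc5)c(Br)c4O[C@H](c4ccc(OCc5ccccc5)c(OCc5ccccc5)c4)[C@@H]3O)c2O[C@@H]1c1ccc(OCc5ccccc5)c(OCc5ccccc5)c1)c1cc(OCc5ccccc5)c(OCc5ccccc5)c(OCc5ccccc5)c1 | intermediate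
19 | epicatechin-(4β→8)-epicatechin 3-O-gallate-(4β→8)-epicatechin 3-O-gallate | O=C(O[C@@H]1[C@@H](c2c(O)cc(O)c3c2O[C@H](c2ccc(O)c(O)c2)[C@H](OC(=O)c2cc(O)c(O)c(O)c2)C3)c2c(O)cc(O)c([C@H]3c4c(O)cc(O)cc4O[C@H](c4ccc(O)c(O)c4)[C@@H]3O)c2O[C@@H]1c1ccc(O)c(O)c1)c1cc(O)c(O)c(O)c1 | target

**Count**
Total steps: 9. Longest linear sequence: 8 (steps 1, 2, 3, 4, 5, 6, 8 and 9; step 7 is a one-step branch from 9, which is drawn on three times).

**Steps most likely to fail**

Step 3. The ion pair may give poor enantioface or endo/exo control. The acetal may ionise by loss of the phenol and then C-benzylate ring A. The product may re-ionise at C4 under the acid and oligomerise. The fallback uses known chemistry and takes the stereochemistry from a different source. It sets out from 5. Treatment with SnCl4 (tin tetrachloride) and 6 in CH2Cl2 at −78 °C, the established achiral oxa-Povarov reaction, should give the racemic cis-fused acetonide F1 as a mixture of C2 epimers. Et3SiH/CF3CO2H then removes the C4 oxygen to give the racemic flavan-3-ol F2. Dess–Martin periodinane gives the flavan-3-one F3, whose C2 is epimerisable. Asymmetric transfer hydrogenation with dynamic kinetic resolution, using RuCl(p-cymene)[(R,R)-TsDPEN] or its enantiomer (whichever gives the 3R carbinol) with HCO2H/Et3N, should give the cis (2R,3R) alcohol, which is 11. For the two extender units, 11 is oxidised at C4 with DDQ in the presence of 2-ethoxyethanol to 4β-(2-ethoxyethoxy)-5,7,3',4'-tetra-O-benzylepicatechin F4. Part of F4 is brominated at C8 with N-bromosuccinimide to the 8-bromo ether F5. F4 takes the place of 9 in step 5 and F5 the place of 16 in step 8, so the fallback comes back to the route at 11, 13 and 18.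

Step 8. The hindered digallate may react slowly. Under the silyl triflate its own interflavan bond may ionise and scramble, and C6 positions may compete. The fallback changes the activation from an oxygen leaving group under a Lewis acid to a sulfur leaving group under a thiophilic silver salt, and sets out from 16. 2-Mercaptobenzothiazole with BF3·OEt2 in CH2Cl2 at −40 °C should open the acetonide at C4 and give 8-bromo-4β-(benzothiazol-2-ylthio)-5,7,3',4'-tetra-O-benzylepicatechin F6. AgBF4 in THF at 0 °C then ionises only the C–S bond of F6 in the presence of 15, under conditions that leave the existing interflavan bond alone. The coupling returns to the route at 18.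

Step 4. Hydride transfer from the silane may be slower than capture of the cation by the product, giving oligomers. The acetonide may also open at the ketal carbon and end as a 3-O-isopropyl ether. The fallback replaces hydride by a much stronger nucleophile and sets out from 9. Benzyl mercaptan with BF3·OEt2 in CH2Cl2 at −78 °C should give 4β-benzylthio-5,7,3',4'-tetra-O-benzylepicatechin F7. Desulfurisation with Raney Ni in EtOH/THF returns to the route at 11.

**Further compounds**
F1 | step 3 | racemic cis-fused 5,7,3',4'-tetra-O-benzylflavan-3,4-diol 3,4-acetonide (mixture of C2 epimers) | CC1(C)OC2C(O1)c1c(OCc3ccccc3)cc(OCc3ccccc3)cc1OC2c1ccc(OCc2ccccc2)c(OCc2ccccc2)c1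
F2 | step 3 | racemic 5,7,3',4'-tetra-O-benzylflavan-3-ol (cis/trans mixture) | OC1Cc2c(OCc3ccccc3)cc(OCc3ccccc3)cc2OC1c1ccc(OCc2ccccc2)c(OCc2ccccc2)c1
F3 | step 3 | racemic 5,7,3',4'-tetra-O-benzylflavan-3-one | O=C1Cc2c(OCc3ccccc3)cc(OCc3ccccc3)cc2OC1c1ccc(OCc2ccccc2)c(OCc2ccccc2)c1
F4 | step 3 | 4β-(2-ethoxyethoxy)-5,7,3',4'-tetra-O-benzylepicatechin | O[C@@H]1[C@@H](OCCOCC)c2c(OCc3ccccc3)cc(OCc3ccccc3)cc2O[C@@H]1c1ccc(OCc2ccccc2)c(OCc2ccccc2)c1
F5 | step 3 | 8-bromo-4β-(2-ethoxyethoxy)-5,7,3',4'-tetra-O-benzylepicatechin | O[C@@H]1[C@@H](OCCOCC)c2c(OCc3ccccc3)cc(OCc3ccccc3)c(Br)c2O[C@@H]1c1ccc(OCc2ccccc2)c(OCc2ccccc2)c1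
F6 | step 8 | 8-bromo-4β-(benzothiazol-2-ylthio)-5,7,3',4'-tetra-O-benzylepicatechin | O[C@@H]1[C@@H](Sc2nc3ccccc3s2)c2c(OCc3ccccc3)cc(OCc3ccccc3)c(Br)c2O[C@@H]1c1ccc(OCc2ccccc2)c(OCc2ccccc2)c1
F7 | step 4 | 4β-benzylthio-5,7,3',4'-tetra-O-benzylepicatechin | O[C@@H]1[C@@H](SCc2ccccc2)c2c(OCc3ccccc3)cc(OCc3ccccc3)cc2O[C@@H]1c1ccc(OCc2ccccc2)c(OCc2ccccc2)c1
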